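The side chain is cut between the vinylic CH of the fifth trisubstituted alkene, counted from the isopropylidene end, and the CH2 next to it. The side chain is a repeat of 1,5-dienes, so each such bond joins an alkenyl carbon to a homoallylic CH2; chroman ring and C2 stereocentre stay spectators. A nickel-catalysed electrochemical decarboxylative alkenylation exploits this: in one operation it forges the C(sp2)–C(sp3) bond and carries the E geometry of an alkenyl iodide into the product. Its precursors are a C24 all-E alkenyl iodide from geranylgeraniol and a carboxylic acid, one carbon longer than needed, made from natural γ-tocotrienol by terminal allylic oxidation and two-carbon extension.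

Key step: step 8

Remark: natural (2R,3'E,7'E)-γ-tocotrienol and all-E geranylgeraniol are taken as purchasable. The C2 stereocentre of the chroman therefore comes from the chiral pool, and no step of the route touches it.

Step 1
Reactants: 1 (R)-γ-tocotrienol
Product: 2 (R)-γ-tocotrienol triisopropylsilyl ether
Conditions: iPr3SiCl, imidazole, DMF, rt
Reagents that add atoms: triisopropylsilyl chloride, CC(C)[Si](Cl)(C(C)C)C(C)C
Why: Silyl ether formation at the only OH group should be clean and shields the oxidation-prone chromanol through the selenium, enolate and radical steps, while the C2 stereocentre is not touched.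

Step 2
Reactants: 2 (R)-γ-tocotrienol triisopropylsilyl ether
Product: 3 (2E,6E,10E)-2,6,10-trimethyl-13-[(2R)-2,7,8-trimethyl-6-(triisopropylsilyloxy)chroman-2-yl]trideca-2,6,10-trien-1-ol
Conditions: SeO2 (cat.), t-BuOOH, salicylic acid (cat.), CH2Cl2, 0 °C to rt, stopped before full conversion, unreacted 2 recycled
Reagents that add atoms: selenium dioxide, O=[Se]=O (oxygen carrier); tert-butyl hydroperoxide, CC(C)(C)OO (terminal oxidant)
Why: Catalytic selenium dioxide allylic oxidation (Riley oxidation: ene reaction, then [2,3]-sigmatropic shift) should pick the most electron-rich and least hindered alkene, the terminal isopropylidene group, and there only the methyl group trans to the chain, which makes the new CH2OH-bearing alkene E.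

Step 3
Reactants: 3 terminal (E)-allylic alcohol
Product: 4 (2E,6E,10E)-1-bromo-2,6,10-trimethyl-13-[(2R)-2,7,8-trimethyl-6-(triisopropylsilyloxy)chroman-2-yl]trideca-2,6,10-triene
Conditions: CBr4, PPh3, CH2Cl2, 0 °C
Reagents that add atoms: carbon tetrabromide, BrC(Br)(Br)Br
Why: Appel reaction, in which bromide displaces the oxyphosphonium group by SN2 at the primary carbon, so neither an allylic shift nor a change of alkene geometry is expected.

Step 4
Reactants: 4 terminal (E)-allylic bromide
Product: 5 (4E,8E,12E)-4,8,12-trimethyl-15-[(2R)-2,7,8-trimethyl-6-(triisopropylsilyloxy)chroman-2-yl]pentadeca-4,8,12-trienoic acid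
Conditions: AcOH, LiN(iPr)2 (2 equiv per AcOH), THF–DMPU, 0 °C to rt; then 4, 0 °C to rt; cold dilute HCl work-up
Reagents that add atoms: acetic acid, CC(=O)O
Why: Alkylation of the acetic acid dianion (lithium α-lithioacetate) should occur at carbon by SN2 displacement of the primary allylic bromide and gives the free acid directly, one carbon longer than the chain needs.

Step 5
Reactants: 6 (2E,6E,10E)-geranylgeraniol
Product: 7 (2E,6E,10E)-geranylgeranyl bromide
Conditions: PBr3, Et2O, −10 to 0 °C
Reagents that add atoms: phosphorus tribromide, BrP(Br)Br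
Why: Bromination of the primary allylic alcohol through its phosphite ester (SN2 displacement) should keep the position and E geometry of the allylic alkene at low temperature.

Step 6
Reactants: 7 (2E,6E,10E)-geranylgeranyl bromide
Product: 9 (5E,9E,13E)-6,10,14,18-tetramethylnonadeca-5,9,13,17-tetraen-1-yne, via trimethylsilyl enyne 8 (not isolated)
Conditions: MeC≡CSiMe3, n-BuLi, THF, −78 °C; then 7, −78 °C to rt; then MeOH, K2CO3, rt
Reagents that add atoms: 1-(trimethylsilyl)propyne, CC#C[Si](C)(C)C
Why: Propargylic alkylation, in which the lithiated silylpropyne (its silyl group keeps attack at the CH2 terminus) displaces the allylic bromide by SN2, and base-mediated methanolysis of the C–Si bond then frees the terminal alkyne.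

Step 7
Reactants: 9 (5E,9E,13E)-6,10,14,18-tetramethylnonadeca-5,9,13,17-tetraen-1-yne
Product: 11 (1E,5E,9E,13E)-1-iodo-2,6,10,14,18-pentamethylnonadeca-1,5,9,13,17-pentaene, via alkenyldimethylalane 10 (not isolated)
Conditions: Me3Al, Cp2ZrCl2 (cat.), CH2Cl2, 0 °C to rt; then I2, THF, −30 to 0 °C
Reagents that add atoms: trimethylaluminium, C[Al](C)C; iodine, II
Why: Zirconium-catalysed methylalumination (Negishi carboalumination) adds methyl and aluminium syn across the terminal alkyne with methyl at the inner carbon, and iodinolysis of the C–Al bond with retention should give the E iodide only.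

Step 8
Reactants: 5 homoallylic carboxylic acid; 11 all-E C24 alkenyl iodide
Product: 13 plastochromanol 8 triisopropylsilyl ether, via N-hydroxyphthalimide ester 12 (not isolated)
Conditions: 5, N-hydroxyphthalimide, iPrN=C=NiPr, DMAP (cat.), THF, rt; then 11, NiCl2·6H2O (cat.), 2,2'-bipyridine (cat.), AgNO3 (substoichiometric), LiCl, DMF–THF, Mg anode, reticulated vitreous carbon cathode, undivided cell, constant current, rt
Reagents that add atoms: N-hydroxyphthalimide, O=C1c2ccccc2C(=O)N1O (its atoms enter intermediate 12 only; none of them remains in 13)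
Why: Low-valent nickel carrying 2,2'-bipyridine, formed at the silver-coated cathode, inserts into the C–I bond of 11 with retention to give an alkenyl complex of divalent nickel, while single-electron reduction of ester 12 releases CO2 and phthalimide anion and leaves a primary radical on the CH2 that bore the carboxyl group; the radical is captured at nickel and reductive elimination from trivalent nickel forms the =CH–CH2 bond, the magnesium anode supplying the electrons. The closest known reaction type is the nickel-electrocatalytic decarboxylative alkenylation of redox-active esters with alkenyl iodides, a reductive cross-electrophile coupling known for joining 4-methylpent-4-enoic acid units to alkenyl iodides in polyprenyl chains, which is the same kind of bond. No ring is closed and no stereocentre is created; the one stereo-element at stake, the E geometry of the new trisubstituted alkene, is set in step 7 and carried through because oxidative addition and reductive elimination both go with retention. The selectivity needed is cross-coupling over dimerisation or reduction of either partner, and it is secured by the different ways the two partners enter the cycle (two-electron insertion for the sp2 iodide, one-electron fragmentation for the sp3 ester) and by a small excess of the acid. The homoallylic radical has no fast cyclisation open to it, since closure onto the nearest alkene is a reversible 3-exo process and the next alkene is only reached through a seven-membered ring, so capture by nickel should win; the silyl ether, the other seven alkenes and the remote C2 stereocentre are inert under these mildly reducing conditions.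

Step 9
Reactants: 13 plastochromanol 8 triisopropylsilyl ether
Product: 14 plastochromanol 8
Conditions: Bu4NF, AcOH, THF, 0 °C to rt, under argon
Reagents that add atoms: none
Why: Fluoride-mediated desilylation of the aryl silyl ether, buffered with acetic acid so that the free chromanol is not exposed as an air-sensitive phenoxide, should leave the eight alkenes and the C2 stereocentre as they are.

Compound list
1 | (R)-γ-tocotrienol, (2R)-2,7,8-trimethyl-2-[(3E,7E)-4,8,12-trimethyltrideca-3,7,11-trien-1-yl]chroman-6-ol | CC(C)=CCC/C(C)=C/CC/C(C)=C/CC[C@]1(C)CCc2cc(O)c(C)c(C)c2O1 | starting material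
2 | (R)-γ-tocotrienol triisopropylsilyl ether | CC(C)=CCC/C(C)=C/CC/C(C)=C/CC[C@]1(C)CCc2cc(O[Si](C(C)C)(C(C)C)C(C)C)c(C)c(C)c2O1 | intermediate
3 | (2E,6E,10E)-2,6,10-trimethyl-13-[(2R)-2,7,8-trimethyl-6-(triisopropylsilyloxy)chroman-2-yl]trideca-2,6,10-trien-1-ol | OC/C(C)=C/CC/C(C)=C/CC/C(C)=C/CC[C@]1(C)CCc2cc(O[Si](C(C)C)(C(C)C)C(C)C)c(C)c(C)c2O1 | intermediate
4 | (2E,6E,10E)-1-bromo-2,6,10-trimethyl-13-[(2R)-2,7,8-trimethyl-6-(triisopropylsilyloxy)chroman-2-yl]trideca-2,6,10-triene | BrC/C(C)=C/CC/C(C)=C/CC/C(C)=C/CC[C@]1(C)CCc2cc(O[Si](C(C)C)(C(C)C)C(C)C)c(C)c(C)c2O1 | intermediate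
5 | (4E,8E,12E)-4,8,12-trimethyl-15-[(2R)-2,7,8-trimethyl-6-(triisopropylsilyloxy)chroman-2-yl]pentadeca-4,8,12-trienoic acid | OC(=O)CC/C(C)=C/CC/C(C)=C/CC/C(C)=C/CC[C@]1(C)CCc2cc(O[Si](C(C)C)(C(C)C)C(C)C)c(C)c(C)c2O1 | intermediate
6 | (2E,6E,10E)-geranylgeraniol | CC(C)=CCC/C(C)=C/CC/C(C)=C/CC/C(C)=C/CO | starting material
7 | (2E,6E,10E)-geranylgeranyl bromide | CC(C)=CCC/C(C)=C/CC/C(C)=C/CC/C(C)=C/CBr | intermediate
8 | trimethyl[(5E,9E,13E)-6,10,14,18-tetramethylnonadeca-5,9,13,17-tetraen-1-yn-1-yl]silane | CC(C)=CCC/C(C)=C/CC/C(C)=C/CC/C(C)=C/CCC#C[Si](C)(C)C | intermediate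
9 | (5E,9E,13E)-6,10,14,18-tetramethylnonadeca-5,9,13,17-tetraen-1-yne | CC(C)=CCC/C(C)=C/CC/C(C)=C/CC/C(C)=C/CCC#C | intermediate
10 | dimethyl[(1E,5E,9E,13E)-2,6,10,14,18-pentamethylnonadeca-1,5,9,13,17-pentaen-1-yl]alane | CC(C)=CCC/C(C)=C/CC/C(C)=C/CC/C(C)=C/CC/C(C)=C/[Al](C)C | intermediate
11 | (1E,5E,9E,13E)-1-iodo-2,6,10,14,18-pentamethylnonadeca-1,5,9,13,17-pentaene | CC(C)=CCC/C(C)=C/CC/C(C)=C/CC/C(C)=C/CC/C(C)=C/I | intermediate
12 | N-hydroxyphthalimide (1,3-dioxoisoindolin-2-yl) ester of acid 5 | O=C(CC/C(C)=C/CC/C(C)=C/CC/C(C)=C/CC[C@]1(C)CCc2cc(O[Si](C(C)C)(C(C)C)C(C)C)c(C)c(C)c2O1)ON3C(=O)c4ccccc4C3=O | intermediate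
13 | plastochromanol 8 triisopropylsilyl ether | CC(C)=CCC/C(C)=C/CC/C(C)=C/CC/C(C)=C/CC/C(C)=C/CC/C(C)=C/CC/C(C)=C/CC/C(C)=C/CC[C@]1(C)CCc2cc(O[Si](C(C)C)(C(C)C)C(C)C)c(C)c(C)c2O1 | intermediate
14 | plastochromanol 8, (2R)-2,7,8-trimethyl-2-[(3E,7E,11E,15E,19E,23E,27E)-4,8,12,16,20,24,28,32-octamethyltritriaconta-3,7,11,15,19,23,27,31-octaen-1-yl]chroman-6-ol | CC(C)=CCC/C(C)=C/CC/C(C)=C/CC/C(C)=C/CC/C(C)=C/CC/C(C)=C/CC/C(C)=C/CC/C(C)=C/CC[C@]1(C)CCc2cc(O)c(C)c(C)c2O1 | target

Total step count: 9 steps.
Longest linear sequence: 6 steps (steps 1, 2, 3, 4, 8 and 9); the iodide branch (steps 5, 6, 7) joins at step 8.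

Steps most likely to fail

Step 8. The primary homoallylic radical may dimerise or be reduced before nickel captures it, and reversible 3-exo closure may erode the geometry of the neighbouring alkene. The two lipophilic partners may also mix poorly with the polar electrolyte. The fallback replaces the radical coupling by a two-electron B-alkyl Suzuki–Miyaura coupling; it sets out from alcohol 3 and iodide 11 and comes back to the route at 13. Alcohol 3 would be oxidised with MnO2 in CH2Cl2 to the (E)-enal F1. Wittig methylenation (Ph3PCH3Br, KN(SiMe3)2, THF) would give the terminal 1,3-diene F2, whose new CH2 becomes the coupling carbon. Hydroboration with 9-borabicyclo[3.3.1]nonane in THF should attack only the monosubstituted vinyl group, at its terminus, to give the B-homoallyl borane F3, which would be used without isolation. Coupling with 11 under PdCl2(dppf), AsPh3 and Cs2CO3 in DMF–THF–H2O should give 13 with retention of the iodide geometry.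

Step 2. The allylic oxidation may run on to the enal, attack the internal allylic positions, or stall at low conversion. The fallback degrades and rebuilds the terminal alkene in place of C–H oxidation; it sets out from 2 and comes back at 3. NBS in aqueous THF at 0 °C should add preferentially to the terminal alkene to give the bromohydrin F4 (either epimer at the CHBr carbon). K2CO3 in MeOH would close it to the terminal epoxide F5. HIO4 in aqueous THF would cleave the epoxide to the trisnor aldehyde F6. A Wittig reaction with the stabilised ylide Ph3P=C(CH3)CO2Et should give the (E)-2-methyl enoate F7, and iBu2AlH in CH2Cl2 at −78 °C would reduce it to 3.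

Step 4. The strongly basic dianion may eliminate the allylic bromide to a diene, attack in the SN2' sense, or attack silicon with loss of the silyl ether. The fallback uses a soft, weakly basic nucleophile and a neutral unmasking; it sets out from 4 and comes back at 5. Alkylation of the sodium salt of diallyl malonate (NaH, THF, 0 °C to rt) with 4 would give the diallyl malonate F8. Pd(OAc)2, PPh3 and HCO2H–Et3N in dioxane under reflux should then remove both allyl groups, and the malonic acid should lose CO2 in the same pot to give 5.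

Further compounds
F1 | step 8 | (2E,6E,10E)-2,6,10-trimethyl-13-[(2R)-2,7,8-trimethyl-6-(triisopropylsilyloxy)chroman-2-yl]trideca-2,6,10-trienal | O=C/C(C)=C/CC/C(C)=C/CC/C(C)=C/CC[C@]1(C)CCc2cc(O[Si](C(C)C)(C(C)C)C(C)C)c(C)c(C)c2O1
F2 | step 8 | triisopropylsilyl ether of (2R)-2,7,8-trimethyl-2-[(3E,7E,11E)-4,8,12-trimethyltetradeca-3,7,11,13-tetraen-1-yl]chroman-6-ol | C=C/C(C)=C/CC/C(C)=C/CC/C(C)=C/CC[C@]1(C)CCc2cc(O[Si](C(C)C)(C(C)C)C(C)C)c(C)c(C)c2O1
F3 | step 8 | 9-{(3E,7E,11E)-3,7,11-trimethyl-14-[(2R)-2,7,8-trimethyl-6-(triisopropylsilyloxy)chroman-2-yl]tetradeca-3,7,11-trien-1-yl}-9-borabicyclo[3.3.1]nonane | C1CC2CCCC(C1)B2CC/C(C)=C/CC/C(C)=C/CC/C(C)=C/CC[C@]3(C)CCc4cc(O[Si](C(C)C)(C(C)C)C(C)C)c(C)c(C)c4O3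
F4 | step 2 | terminal bromohydrin of 2, (6E,10E)-3-bromo-2,6,10-trimethyl-13-[(2R)-2,7,8-trimethyl-6-(triisopropylsilyloxy)chroman-2-yl]trideca-6,10-dien-2-ol | CC(C)(O)C(Br)CC/C(C)=C/CC/C(C)=C/CC[C@]1(C)CCc2cc(O[Si](C(C)C)(C(C)C)C(C)C)c(C)c(C)c2O1
F5 | step 2 | terminal epoxide of 2 (3,3-dimethyloxiran-2-yl end group) | CC1(C)OC1CC/C(C)=C/CC/C(C)=C/CC[C@]2(C)CCc3cc(O[Si](C(C)C)(C(C)C)C(C)C)c(C)c(C)c3O2
F6 | step 2 | (4E,8E)-4,8-dimethyl-11-[(2R)-2,7,8-trimethyl-6-(triisopropylsilyloxy)chroman-2-yl]undeca-4,8-dienal | O=CCC/C(C)=C/CC/C(C)=C/CC[C@]1(C)CCc2cc(O[Si](C(C)C)(C(C)C)C(C)C)c(C)c(C)c2O1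
F7 | step 2 | ethyl (2E,6E,10E)-2,6,10-trimethyl-13-[(2R)-2,7,8-trimethyl-6-(triisopropylsilyloxy)chroman-2-yl]trideca-2,6,10-trienoate | CCOC(=O)/C(C)=C/CC/C(C)=C/CC/C(C)=C/CC[C@]1(C)CCc2cc(O[Si](C(C)C)(C(C)C)C(C)C)c(C)c(C)c2O1
F8 | step 4 | diallyl 2-{(2E,6E,10E)-2,6,10-trimethyl-13-[(2R)-2,7,8-trimethyl-6-(triisopropylsilyloxy)chroman-2-yl]trideca-2,6,10-trien-1-yl}malonate | C=CCOC(=O)C(C(=O)OCC=C)C/C(C)=C/CC/C(C)=C/CC/C(C)=C/CC[C@]1(C)CCc2cc(O[Si](C(C)C)(C(C)C)C(C)C)c(C)c(C)c2O1
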